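**Retrosynthetic overview**
1. Target ⇐ desilylation and C4–O methacrylation of the bicyclic α-methylene lactone alcohol 16, itself from α-methylenation of lactone 14.
2. The six-membered carbocycle is closed last (C4–C3a bond) by a SmI2 ketyl–olefin cyclisation of enal-butenolide 13; this sets C4 and C3a.
3. The lactone ring comes in preformed: 13 ⇐ silyloxydiene 9 + 5-acetoxyfuranone 12 (from furfural) by a new catalytic enantioselective vinylogous Mukaiyama-type coupling that sets C7a.
4. 9 ⇐ tetrasubstituted enal 6 (directed aldol condensation of (S)-citronellal with silyloxyacetone), after cleavage of the prenyl terminus to the primary alcohol.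
5. (S)-Citronellal ⇐ geranial by organocatalytic transfer hydrogenation (first stereocentre).

Assumption: the catalyst antipode named in step 1 is the one that gives the configuration drawn; if a screen shows the opposite sense, the mirror-image catalyst is used. In step 6, whichever catalyst antipode gives the drawn configuration in a screen is meant.
Assumption: 11 and 12 are racemic intermediates made from achiral furfural; their C5 centre is destroyed on ionisation in step 6.

**Step 1**
Reactants: 1 geranial
Product: 2 (S)-citronellal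
Conditions: Hantzsch ester (1.1 equiv), morpholinium salt of (S)-TRIP phosphoric acid (20 mol%), dioxane, 50 °C
Reagents that add atoms: none
Why: Counteranion-directed iminium transfer hydrogenation, in which the morpholinium iminium ion paired with the chiral phosphate takes hydride from the Hantzsch ester on one face of C3 and sets the (S) methyl centre (E/Z iminium ions interconvert, so the reduction is stereoconvergent).

**Step 2**
Reactants: 2 (S)-citronellal; 3 1-{[tert-butyl(dimethyl)silyl]oxy}propan-2-one
Product: 6 4-{[tert-butyl(dimethyl)silyl]oxy}-3-methyl-2-[(2S)-6-methylhept-5-en-2-yl]but-2-enal (E/Z mixture), via aldimine 4 (not isolated), via hydroxy-imine 5 (not isolated)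
Conditions: c-HexNH2, MgSO4, Et2O; LiN(i-Pr)2, THF, −78 °C; 3, −78 → −20 °C; aq. oxalic acid, hexane, rt
Reagents that add atoms: none
Why: Wittig directed aldol condensation, in which the lithium aza-enolate adds to the chelating α-silyloxy ketone and acid hydrolysis with β-elimination of the tertiary carbinol gives the conjugated enal; the β-stereocentre is not enolisable and the alkene geometry does not matter because it is erased in step 4 and re-set in step 7.

**Step 3**
Reactants: 6 enal
Product: 8 4-{[tert-butyl(dimethyl)silyl]oxy}-2-[(2S)-5-hydroxypentan-2-yl]-3-methylbut-2-enal (E/Z mixture), via dialdehyde 7 (not isolated)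
Conditions: O3 (1 equiv, Sudan Red 7B end point), CH2Cl2, −78 °C; Me2S; then NaBH(OAc)3, AcOH, 0 °C
Reagents that add atoms: ozone, [O-][O+]=O
Why: Chemoselective ozonolysis of the electron-rich trisubstituted alkene (the enal C=C is electron-poor and fully substituted), then reduction of only the unhindered saturated aldehyde by the mild acyloxyborohydride.

**Step 4**
Reactants: 8 hydroxy enal
Product: 9 1-{[tert-butyl(dimethyl)silyl]oxy}-2-[(2S)-5-{[tert-butyl(dimethyl)silyl]oxy}pentan-2-yl]-3-({[tert-butyl(dimethyl)silyl]oxy}methyl)buta-1,3-diene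
Conditions: TBSOTf (2.4 equiv), Et3N, CH2Cl2, −78 → 0 °C
Reagents that add atoms: tert-butyldimethylsilyl trifluoromethanesulfonate, CC(C)(C)[Si](C)(C)OS(=O)(=O)C(F)(F)F
Why: Soft enolisation, in which the silyl triflate silylates the primary alcohol and the aldehyde oxygen and Et3N removes the most accessible γ-proton (the methyl group) to give the 1-silyloxydiene, a vinylogous enol silane.

**Step 5**
Reactants: 10 furfural
Product: 12 5-acetoxyfuran-2(5H)-one (racemic), via 5-hydroxyfuran-2(5H)-one 11 (not isolated)
Conditions: O2, hν (visible), tetraphenylporphyrin (cat.), CH2Cl2/MeOH, 0 °C; concentrate; Ac2O, pyridine, DMAP (cat.), CH2Cl2, 0 °C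
Reagents that add atoms: oxygen, O=O; acetic anhydride, CC(=O)OC(C)=O
Why: Schenck [4+2] photooxygenation of the furan by singlet oxygen, methanolysis of the endoperoxide with loss of methyl formate, then acetylation of the hydroxybutenolide.

**Step 6**
Reactants: 9 silyloxydiene; 12 5-acetoxyfuran-2(5H)-one
Product: 13 (5R)-5-{(4S)-7-{[tert-butyl(dimethyl)silyl]oxy}-2-({[tert-butyl(dimethyl)silyl]oxy}methyl)-3-formyl-4-methylhept-2-en-1-yl}furan-2(5H)-one (E/Z mixture)
Conditions: chiral imidodiphosphorimidate (IDPi) Brønsted acid (3 mol%, the enantiomer that gives 13), toluene, −78 °C; aq. NaHCO3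
Reagents that add atoms: none
Why: Proposed new method: the silylated imidodiphosphorimidate (a silylium–chiral anion pair formed from the catalyst and a trace of 9) ionises the acetate of either enantiomer of 12 to the planar furanone oxocarbenium ion held in the confined chiral anion, the terminal CH2 of the diene (its only unhindered nucleophilic carbon) adds to one face of C5 to set the 5R centre, and silyl transfer to acetate turns the catalyst over; the closest known reactions are imidodiphosphorimidate-catalysed Mukaiyama additions of enol silanes to cyclic oxocarbenium ions from lactol acetates and vinylogous Mukaiyama aldol reactions.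

**Step 7**
Reactants: 13 enal-butenolide
Product: 14 (3aS,4S,7aR)-5-[(2S)-5-{[tert-butyl(dimethyl)silyl]oxy}pentan-2-yl]-6-({[tert-butyl(dimethyl)silyl]oxy}methyl)-4-hydroxy-3a,4,7,7a-tetrahydro-1-benzofuran-2(3H)-one
Conditions: SmI2 (2.5 equiv, slow addition), HMPA, t-BuOH (2 equiv), THF, −78 °C
Reagents that add atoms: none
Why: SmI2 ketyl–olefin radical cyclisation, in which the enal ketyl radical anion (whose C2–C3 bond can rotate, so both alkene isomers converge) attacks the β-carbon of the butenolide from the face carrying the tether to give the cis ring fusion, and the HMPA-solvated, non-chelated samarium alkoxide sits anti to the developing lactone enolate to give the 4S alcohol trans to the lactone carbon.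

**Step 8**
Reactants: 14 hydroxy lactone
Product: 16 (3aS,4S,7aR)-5-[(2S)-5-{[tert-butyl(dimethyl)silyl]oxy}pentan-2-yl]-6-({[tert-butyl(dimethyl)silyl]oxy}methyl)-4-hydroxy-3-methylidene-3a,4,7,7a-tetrahydro-1-benzofuran-2(3H)-one, via Mannich base 15 (not isolated)
Conditions: LiN(SiMe3)2 (2.3 equiv), THF, −78 °C; Me2N=CH2+ I−; then MeI, MeOH, rt; aq. NaHCO3, CH2Cl2
Reagents that add atoms: N,N-dimethylmethyleneiminium iodide, C=[N+](C)C.[I-]
Why: Eschenmoser α-methylenation, in which the lactone enolate is aminomethylated (Mannich reaction) and the quaternised amine eliminates to the exocyclic methylene, the only possible regiochemistry.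

**Step 9**
Reactants: 16 α-methylene lactone alcohol
Product: 17 (3aR,4S,7aR)-5-[(2S)-5-{[tert-butyl(dimethyl)silyl]oxy}pentan-2-yl]-6-({[tert-butyl(dimethyl)silyl]oxy}methyl)-3-methylidene-2-oxo-2,3,3a,4,7,7a-hexahydro-1-benzofuran-4-yl 2-methylprop-2-enoate
Conditions: methacrylic anhydride, DMAP, Et3N, CH2Cl2, 0 °C → rt
Reagents that add atoms: methacrylic anhydride, CC(=C)C(=O)OC(=O)C(C)=C
Why: DMAP-catalysed acylation of the only free hydroxyl, with retention at C4.

**Step 10**
Reactants: 17 bis-silyl ether
Product: 18 (3aR,4S,7aR)-6-(hydroxymethyl)-5-[(2S)-5-hydroxypentan-2-yl]-3-methylidene-2-oxo-2,3,3a,4,7,7a-hexahydro-1-benzofuran-4-yl 2-methylprop-2-enoate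
Conditions: HF·pyridine, pyridine, THF, 0 °C → rt
Reagents that add atoms: none
Why: Fluoride-mediated cleavage of both primary silyl ethers under buffered, non-basic conditions that spare the two acrylate units and the allylic ester.

**Compound list**
1 | geranial, (2E)-3,7-dimethylocta-2,6-dienal | O=C/C=C(C)/CCC=C(C)C | starting material
2 | (S)-citronellal, (3S)-3,7-dimethyloct-6-enal | O=CC[C@@H](C)CCC=C(C)C | intermediate
3 | 1-{[tert-butyl(dimethyl)silyl]oxy}propan-2-one | CC(=O)CO[Si](C)(C)C(C)(C)C | starting material
4 | (3S)-N-cyclohexyl-3,7-dimethyloct-6-en-1-imine | C(=NC1CCCCC1)C[C@@H](C)CCC=C(C)C | intermediate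
5 | β-hydroxy imine from 4 and 3 (mixture at the two new centres) | C(=NC1CCCCC1)C([C@@H](C)CCC=C(C)C)C(C)(O)CO[Si](C)(C)C(C)(C)C | intermediate
6 | 4-{[tert-butyl(dimethyl)silyl]oxy}-3-methyl-2-[(2S)-6-methylhept-5-en-2-yl]but-2-enal (E/Z) | O=CC([C@@H](C)CCC=C(C)C)=C(C)CO[Si](C)(C)C(C)(C)C | intermediate
7 | 4-{[tert-butyl(dimethyl)silyl]oxy}-3-methyl-2-[(2S)-5-oxopentan-2-yl]but-2-enal (E/Z) | O=CC([C@@H](C)CCC=O)=C(C)CO[Si](C)(C)C(C)(C)C | intermediate
8 | 4-{[tert-butyl(dimethyl)silyl]oxy}-2-[(2S)-5-hydroxypentan-2-yl]-3-methylbut-2-enal (E/Z) | O=CC([C@@H](C)CCCO)=C(C)CO[Si](C)(C)C(C)(C)C | intermediate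
9 | tris-silyl diene (see step 4) | C=C(CO[Si](C)(C)C(C)(C)C)C(=CO[Si](C)(C)C(C)(C)C)[C@@H](C)CCCO[Si](C)(C)C(C)(C)C | intermediate
10 | furfural | O=Cc1ccco1 | starting material
11 | 5-hydroxyfuran-2(5H)-one (racemic) | OC1OC(=O)C=C1 | intermediate
12 | 5-acetoxyfuran-2(5H)-one (racemic) | CC(=O)OC1OC(=O)C=C1 | intermediate
13 | (5R)-butenolide enal (see step 6; E/Z) | O=CC([C@@H](C)CCCO[Si](C)(C)C(C)(C)C)=C(CO[Si](C)(C)C(C)(C)C)C[C@@H]1C=CC(=O)O1 | intermediate
14 | (3aS,4S,7aR)-hydroxy lactone (see step 7) | O[C@@H]1C([C@@H](C)CCCO[Si](C)(C)C(C)(C)C)=C(CO[Si](C)(C)C(C)(C)C)C[C@H]2OC(=O)C[C@@H]12 | intermediate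
15 | 3-[(dimethylamino)methyl] derivative of 14 (mixture at C3) | O[C@@H]1C([C@@H](C)CCCO[Si](C)(C)C(C)(C)C)=C(CO[Si](C)(C)C(C)(C)C)C[C@H]2OC(=O)C(CN(C)C)[C@@H]12 | intermediate
16 | (3aS,4S,7aR)-α-methylene lactone alcohol (see step 8) | O[C@@H]1C([C@@H](C)CCCO[Si](C)(C)C(C)(C)C)=C(CO[Si](C)(C)C(C)(C)C)C[C@H]2OC(=O)C(=C)[C@@H]12 | intermediate
17 | bis-silyl ether of the target (see step 9) | C=C(C)C(=O)O[C@@H]1C([C@@H](C)CCCO[Si](C)(C)C(C)(C)C)=C(CO[Si](C)(C)C(C)(C)C)C[C@H]2OC(=O)C(=C)[C@@H]12 | intermediate
18 | CNP0142089.2 (see step 10) | C=C(C)C(=O)O[C@@H]1C([C@@H](C)CCCO)=C(CO)C[C@H]2OC(=O)C(=C)[C@@H]12 | target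

**Totals**
Total step count: 10. Longest linear sequence: 9 (steps 1–4 and 6–10, from geranial).

**Three steps most likely to fail**

Step 6 (the new coupling). The acyl-substituted oxocarbenium ion may ionise poorly, a Diels–Alder reaction between 9 and the butenolide may compete, and facial control at C5 is unproven. Fallback with known chemistry: setting out from 9 and 12, promote the same vinylogous Mukaiyama-type substitution with the achiral Lewis acid BF3·OEt2 (CH2Cl2, −78 °C), as is known for enol silanes and 5-acyloxybutenolides. This gives 13 together with its C5 epimer, the (5S)-butenolide enal F3, which are separated by chromatography. F3 is recycled by equilibrating the acidic butenolide γ-centre with catalytic Et3N and separating again. The route is rejoined at 13.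

Step 7 (SmI2 cyclisation). The conjugated aldehyde may be reduced 1,4, a carbanion at C3 may expel the allylic silyloxy group, and the C4 epimer may form. Fallback: setting out from 13, replace the two-electron organosamarium manifold by a neutral tin-ketyl radical chain (Bu3SnH, AIBN, benzene, 80 °C, syringe-pump addition). The allylic O-stannyl ketyl, which never becomes a carbanion, cyclises onto the butenolide and abstracts hydrogen to give the O-tributylstannyl ether of 14 F4. Work-up with aqueous KF cleaves it, and the route is rejoined at 14.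

Step 2 (directed aldol condensation). The α-branched aza-enolate must add to a hindered, enolisable ketone, and retro-aldol cleavage or incomplete dehydration are possible. Fallback: setting out from 2, switch from the basic aza-enolate to a Lewis-acid Mukaiyama aldol. Form the trimethylsilyl enol ether of citronellal F1 (Me3SiCl, Et3N, NaI, MeCN), add it to 3 under TiCl4 chelation control (CH2Cl2, −78 °C) to give the β-hydroxy aldehyde F2, and dehydrate with catalytic pyridinium p-toluenesulfonate (benzene, 60 °C). The route is rejoined at 6.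

**Further compounds**
F1 | step 2 | trimethyl{[(3S)-3,7-dimethylocta-1,6-dien-1-yl]oxy}silane | C[Si](C)(C)OC=C[C@@H](C)CCC=C(C)C
F2 | step 2 | 4-{[tert-butyl(dimethyl)silyl]oxy}-3-hydroxy-3-methyl-2-[(2S)-6-methylhept-5-en-2-yl]butanal | O=CC([C@@H](C)CCC=C(C)C)C(C)(O)CO[Si](C)(C)C(C)(C)C
F3 | step 6 | (5S) epimer of 13 | O=CC([C@@H](C)CCCO[Si](C)(C)C(C)(C)C)=C(CO[Si](C)(C)C(C)(C)C)C[C@H]1C=CC(=O)O1
F4 | step 7 | O-tributylstannyl ether of 14 | CCCC[Sn](CCCC)(CCCC)O[C@@H]1C([C@@H](C)CCCO[Si](C)(C)C(C)(C)C)=C(CO[Si](C)(C)C(C)(C)C)C[C@H]2OC(=O)C[C@@H]12
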